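Locants (phthalide numbering): butenolide half C1, O2, C3, C3a, C4–C7, C7a, C8–C11 (ring A = C3a–C7a); enol-lactone half primed (ring B = C3a'–C7a'); cyclobutane = C6, C7, C3a', C7a'.
Retrosynthesis: the butenolide O2–C3 and C3a–C3 bonds are cut last (ring-A cyclohexenecarboxylic acid + C5 alkyne); then C7a–C1 (carbonylation), the enol-lactone O2'–C3' and C8'–C9' bonds (iodolactonization, Negishi), C6'=C7' (ring-closing metathesis) and the cyclobutane bonds C6–C7a' and C7–C3a' (intramolecular [2+2]).
Forward: a 3-vinyl-4-(carboxymethyl)-5-methoxyfuranone from mucobromic acid is esterified with (R)-cyclohex-2-en-1-ol (ring A); photocycloaddition forms the cyclobutane, metathesis closes ring B, the masked aldehyde C3' becomes lactone B, ring A becomes the enoic acid, and the butenolide is closed last.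
Stereochemistry: the carbinol centre of (R)-cyclohex-2-en-1-ol sets C6, C7, C3a' and C7a' through a cis-fused six-membered lactone tether and is then oxidized away; C3'=C8' (E) comes from anti iodolactonization and stereoretentive Negishi coupling, C3=C8 (Z) from anti oxymetalation.
Enabling feature of the key step: on the ring-A alkene the carboxyl on C7a and the lone vinylic hydrogen on C3a are held cis by the ring, so carboxylate-directed metalation is confined to C3a, and the pentynyl group placed there holds its inner carbon (C3) 1,5 to the carboxyl oxygen for 5-exo-dig closure.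
Key step: step 17

Remark: the methoxy acetal carbon C3' is formed racemic in step 1 and is carried as both epimers (no descriptor in the SMILES) until step 10 removes it; (R)-cyclohex-2-en-1-ol and zinc reagent 3 are taken as commercial.

Step 1
Reactants: 1 mucobromic acid (3,4-dibromo-5-hydroxyfuran-2(5H)-one)
Product: 2 3,4-dibromo-5-methoxyfuran-2(5H)-one (racemic)
Conditions: MeOH, H2SO4 (cat.), reflux
Reagents that add atoms: methanol, CO
Why: Acid-catalysed acetalization of the cyclic lactol (pseudo-acid) with methanol gives the methyl pseudo-ester, which masks the aldehyde that will become C3' and is formed as a racemic acetal.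

Step 2
Reactants: 2 3,4-dibromo-5-methoxyfuran-2(5H)-one; 3 (2-tert-butoxy-2-oxoethyl)zinc bromide
Product: 4 tert-butyl 2-(4-bromo-2-methoxy-5-oxo-2,5-dihydrofuran-3-yl)acetate
Conditions: Pd(dba)2 (5 mol %), P(t-Bu)3 (5 mol %), THF, rt
Reagents that add atoms: none
Why: Negishi coupling of a Reformatsky zinc enolate in which zerovalent palladium inserts first into the C–Br bond β to the lactone carbonyl (a vinylogous acyl bromide), so that the acetate arm (C4', C5') enters next to the acetal carbon and the α-bromide is kept.

Step 3
Reactants: 4 tert-butyl 2-(4-bromo-2-methoxy-5-oxo-2,5-dihydrofuran-3-yl)acetate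
Product: 5 tert-butyl 2-(4-ethenyl-2-methoxy-5-oxo-2,5-dihydrofuran-3-yl)acetate
Conditions: Bu3SnCH=CH2, PdCl2(PPh3)2 (5 mol %), toluene, 80 °C
Reagents that add atoms: tributyl(vinyl)stannane, C=C[Sn](CCCC)(CCCC)CCCC
Why: Stille coupling of the remaining α-bromide with retention of the ring alkene places the vinyl group (the future C7') on the future C7a'.

Step 4
Reactants: 5 tert-butyl 2-(4-ethenyl-2-methoxy-5-oxo-2,5-dihydrofuran-3-yl)acetate; 6 (R)-cyclohex-2-en-1-ol
Product: 8 (R)-cyclohex-2-en-1-yl 2-(4-ethenyl-2-methoxy-5-oxo-2,5-dihydrofuran-3-yl)acetate, via carboxylic acid 7 (not isolated)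
Conditions: TFA, CH2Cl2, 0 °C, then evaporation; 6, EDC·HCl, DMAP (cat.), CH2Cl2, 0 °C to rt
Reagents that add atoms: none
Why: Acidolysis of the tert-butyl ester leaves the methyl pseudo-ester intact, and Steglich-type carbodiimide esterification acylates the allylic alcohol at oxygen without touching its stereocentre, which becomes the control element of step 5.

Step 5
Reactants: 8 (R)-cyclohex-2-en-1-yl 2-(4-ethenyl-2-methoxy-5-oxo-2,5-dihydrofuran-3-yl)acetate
Product: 9 photocycloadduct: cyclobutane C6–C7–C3a'–C7a' cis-fused to ring A (7aR, C7a carrying the ester oxygen), to the six-membered tether lactone C7a–O–C5'(=O)–C4'H2–C3a' and to the 3'-methoxy γ-lactone C7a'–C1'(=O)–O–C3'; vinyl on C7a'; ring A syn to the C4' arm and to the vinyl group, γ-lactone anti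
Conditions: thioxanthen-9-one (10 mol %), MeCN (5 mM), 405 nm LEDs, rt, argon
Reagents that add atoms: none
Why: Triplet-sensitized intramolecular [2+2] photocycloaddition of the furanone diene with the tethered cyclohexene, in which the four-atom ester tether allows only bonding of C3a' to C7 (six-membered lactone) followed by closure of C7a' onto C6, the four stereocentres C6, C7, C3a' and C7a' are set by the (R) carbinol carbon because the tether lactone, ring A and the furanone must all be cis-fused to the new cyclobutane, and the vinyl group survives as in sensitized diene–alkene cycloadditions that give vinylcyclobutanes.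

Step 6
Reactants: 9 photocycloadduct
Product: 10 diol: tether lactone opened to C3a'–CH2CH2OH and a free 7a-hydroxyl; pseudo-ester and vinyl retained
Conditions: LiBH4 (1.2 equiv), THF, −10 °C; aq. NH4Cl
Reagents that add atoms: none
Why: Chemoselective lithium borohydride reduction opens the unhindered δ-lactone to the diol, whereas the pseudo-ester carbonyl is shielded by the two adjacent quaternary carbons C7a' and C3a', and no stereocentre is affected.

Step 7
Reactants: 10 diol
Product: 11 primary iodide: C3a'–CH2CH2I, 7a-hydroxyl free
Conditions: I2, PPh3, imidazole, THF, 0 °C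
Reagents that add atoms: iodine, II
Why: Garegg–Samuelsson (Appel-type) iodination converts the unhindered primary alcohol into the iodide in preference to the secondary ring-A alcohol.

Step 8
Reactants: 11 primary iodide
Product: 12 diene: but-3-enyl on C3a', vinyl on C7a', 7a-hydroxyl free
Conditions: CH2=CHMgBr (3 equiv), CuI (10 mol %), THF, −30 to 0 °C
Reagents that add atoms: vinylmagnesium bromide, C=C[Mg]Br
Why: Copper-catalysed (Kochi-type) coupling of the primary iodide with the vinyl Grignard reagent builds the but-3-enyl arm, the first equivalent of reagent converting the alcohol into a poorly nucleophilic magnesium alkoxide.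

Step 9
Reactants: 12 diene
Product: 13 propellane: cyclohexene ring B (C6'=C7') closed on the C3a'–C7a' bond; 3'-methoxy γ-lactone and 7a-hydroxyl retained
Conditions: second-generation Grubbs catalyst (H2IMes)(PCy3)Cl2Ru=CHPh (5 mol %), CH2Cl2 (5 mM), 40 °C
Reagents that add atoms: none
Why: Ring-closing metathesis of the but-3-enyl arm on C3a' with the vinyl group on C7a', which are cis on the cyclobutane, closes cyclohexene ring B with its double bond at C6'=C7' and expels ethene.

Step 10
Reactants: 13 propellane pseudo-ester
Product: 15 alkynoic acid: ethynyl on C3a' and CO2H on C7a' (cis on the cyclobutane), 7a-hydroxyl free, via lactol 14 (not isolated)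
Conditions: 2 M HCl, THF, rt, then concentration; MeC(O)C(N2)P(O)(OMe)2, K2CO3, MeOH, 0 °C to rt; acidic work-up
Reagents that add atoms: water, O; dimethyl (1-diazo-2-oxopropyl)phosphonate, COP(=O)(OC)C(=[N+]=[N-])C(C)=O
Why: Acid hydrolysis of the pseudo-ester gives the lactol, whose ring-opened aldehyde–carboxylate undergoes Seyferth–Gilbert homologation with the Bestmann–Ohira reagent, and the aldehyde carbon sits on a quaternary centre so nothing can epimerize.

Step 11
Reactants: 15 alkynoic acid
Product: 16 (E)-iodomethylene enol lactone B (iodine trans to O2'), 7a-hydroxyl free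
Conditions: I2, NaHCO3, MeCN, 0 °C, dark
Reagents that add atoms: iodine, II
Why: Iodolactonization in which the carboxylate, cis to the ethynyl group on the cyclobutane, opens the iodonium ion of the alkyne anti in the 5-exo-dig mode, so that iodine ends trans to the ring oxygen.

Step 12
Reactants: 16 (E)-iodomethylene enol lactone
Product: 17 (E)-butylidene enol lactone B with the 7a-hydroxyl on ring A
Conditions: n-PrZnBr (3 equiv), Pd(dppf)Cl2 (5 mol %), THF, rt
Reagents that add atoms: propylzinc bromide, CCC[Zn]Br
Why: Negishi coupling of the alkenyl iodide with the alkylzinc halide proceeds with retention at the sp2 carbon, which fixes propyl trans to the lactone oxygen in the (E)-butylidene group, and the organozinc does not attack the lactone.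

Step 13
Reactants: 17 (E)-butylidene enol lactone alcohol
Product: 18 ring-A ketone (C7a=O)
Conditions: Dess–Martin periodinane, NaHCO3, CH2Cl2, rt
Reagents that add atoms: none
Why: Dess–Martin oxidation of the secondary alcohol under buffered conditions removes the stereocentre that served as control element and spares the acid- and base-sensitive enol lactone.

Step 14
Reactants: 18 ring-A ketone
Product: 20 enol triflate (C7a=C3a, OTf on C7a), via potassium enolate 19 (not isolated)
Conditions: KN(SiMe3)2, THF, −78 °C; then PhNTf2
Reagents that add atoms: N-phenylbis(trifluoromethanesulfonimide), O=S(=O)(N(c1ccccc1)S(=O)(=O)C(F)(F)F)C(F)(F)F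
Why: Kinetic deprotonation takes place at the C3a methylene, since an enolate toward the ring-fusion carbon C7 would place a double bond exocyclic to the cyclobutane, and O-sulfonylation of the potassium enolate gives the C7a=C3a enol triflate.

Step 15
Reactants: 20 enol triflate
Product: 21 ring-A enoic acid (CO2H on C7a, hydrogen on C3a)
Conditions: Pd(OAc)2 (5 mol %), dppf (10 mol %), KOAc, CO (1 atm), DMSO, 60 °C; aq. acid work-up
Reagents that add atoms: carbon monoxide, [C-]#[O+]; water, O
Why: Palladium-catalysed hydroxycarbonylation of the alkenyl triflate, with acetate as the nucleophile and hydrolysis of the mixed anhydride on work-up, puts the C1 carboxyl on C7a without a strong nucleophile that could open the enol lactone.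

Step 16
Reactants: 22 pent-1-yne
Product: 23 1-bromopent-1-yne
Conditions: NBS, AgNO3 (10 mol %), acetone, rt
Reagents that add atoms: N-bromosuccinimide, O=C1CCC(=O)N1Br
Why: Silver-catalysed electrophilic bromination of the terminal alkyne C–H bond with N-bromosuccinimide.

Step 17
Reactants: 21 ring-A enoic acid; 23 1-bromopent-1-yne
Product: 25 target compound, via enynoic acid 24 (not isolated)
Conditions: [RuCl2(p-cymene)]2 (5 mol %), MesCO2K (30 mol %), K2CO3 (2 equiv), 1,4-dioxane, 80 °C; then AgNO3 (10 mol %), acetone, rt, dark
Reagents that add atoms: none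
Why: Proposed new method: the carboxylate binds divalent ruthenium and, by concerted metalation–deprotonation, ruthenates the only C–H bond it can reach through a five-membered metallacycle, the vinylic C3a–H held cis to the carboxyl, after which insertion of the bromoalkyne and β-bromide elimination give the 2-(pent-1-ynyl) enoic acid 24. Monovalent silver then activates the alkyne, the carboxylate oxygen attacks its inner carbon C3 anti to the metal, and protodemetalation releases the butenolide. The closest known reaction types are the ruthenium-carboxylate-catalysed ortho C–H alkynylation of benzoic acids with bromoalkynes, the ruthenium-catalysed C–H/O–H annulation of acrylic acids with alkynes, and the silver-catalysed cycloisomerization of (Z)-2-en-4-ynoic acids to (Z)-γ-ylidene butenolides. The butenolide ring closes in the 5-exo-dig mode. No stereocentre is formed, and the (Z) geometry of C3=C8 follows from anti addition of oxygen and hydrogen across the alkyne. The step needs site selectivity (secured by the cis relationship of carboxyl and C3a–H on the ring-A alkene), 5-exo over 6-endo closure (favoured by silver for alkyl-substituted enynoic acids) and survival of the (E) enol lactone (no nucleophilic base and no acid).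

Compound list
1 | mucobromic acid (3,4-dibromo-5-hydroxyfuran-2(5H)-one) | OC1OC(=O)C(Br)=C1Br | starting material
2 | 3,4-dibromo-5-methoxyfuran-2(5H)-one (racemic) | COC1OC(=O)C(Br)=C1Br | intermediate
3 | (2-tert-butoxy-2-oxoethyl)zinc bromide | CC(C)(C)OC(=O)C[Zn]Br | starting material
4 | tert-butyl 2-(4-bromo-2-methoxy-5-oxo-2,5-dihydrofuran-3-yl)acetate (racemic) | COC1OC(=O)C(Br)=C1CC(=O)OC(C)(C)C | intermediate
5 | tert-butyl 2-(4-ethenyl-2-methoxy-5-oxo-2,5-dihydrofuran-3-yl)acetate (racemic) | COC1OC(=O)C(C=C)=C1CC(=O)OC(C)(C)C | intermediate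
6 | (R)-cyclohex-2-en-1-ol | O[C@H]1C=CCCC1 | starting material
7 | 2-(4-ethenyl-2-methoxy-5-oxo-2,5-dihydrofuran-3-yl)acetic acid | COC1OC(=O)C(C=C)=C1CC(=O)O | intermediate
8 | (R)-cyclohex-2-en-1-yl 2-(4-ethenyl-2-methoxy-5-oxo-2,5-dihydrofuran-3-yl)acetate (both acetal epimers) | COC1OC(=O)C(C=C)=C1CC(=O)O[C@H]1C=CCCC1 | intermediate
9 | photocycloadduct: cyclobutane fused to ring A (7aR), to the six-membered tether lactone and to the 3'-methoxy γ-lactone; vinyl on C7a' (both C3' epimers) | COC1OC(=O)[C@]2(C=C)[C@H]3CCC[C@H]4OC(=O)C[C@@]12[C@@H]34 | intermediate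
10 | diol: C3a'–CH2CH2OH and 7a-hydroxyl | COC1OC(=O)[C@]2(C=C)[C@H]3CCC[C@@H](O)[C@H]3[C@]12CCO | intermediate
11 | primary iodide: C3a'–CH2CH2I | COC1OC(=O)[C@]2(C=C)[C@H]3CCC[C@@H](O)[C@H]3[C@]12CCI | intermediate
12 | diene: but-3-enyl on C3a', vinyl on C7a' | COC1OC(=O)[C@]2(C=C)[C@H]3CCC[C@@H](O)[C@H]3[C@]12CCC=C | intermediate
13 | propellane with ring B (C6'=C7'), 3'-methoxy γ-lactone, 7a-hydroxyl | COC1OC(=O)[C@@]23C=CCC[C@@]12[C@@H]1[C@H](O)CCC[C@@H]13 | intermediate
14 | lactol (3'-hydroxy γ-lactone) | OC1OC(=O)[C@@]23C=CCC[C@@]12[C@@H]1[C@H](O)CCC[C@@H]13 | intermediate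
15 | alkynoic acid: ethynyl on C3a', CO2H on C7a', 7a-hydroxyl | C#C[C@]12CCC=C[C@@]1(C(=O)O)[C@H]1CCC[C@@H](O)[C@@H]21 | intermediate
16 | (E)-iodomethylene enol lactone B, 7a-hydroxyl | O[C@@H]2CCC[C@H]1[C@@H]2[C@@]23CCC=C[C@@]12C(=O)O/C3=C/I | intermediate
17 | (E)-butylidene enol lactone B, 7a-hydroxyl | O[C@@H]2CCC[C@H]1[C@@H]2[C@@]23CCC=C[C@@]12C(=O)O/C3=C/CCC | intermediate
18 | ring-A ketone (C7a=O) | O=C2CCC[C@H]1[C@@H]2[C@@]23CCC=C[C@@]12C(=O)O/C3=C/CCC | intermediate
19 | potassium enolate of 18 (C7a=C3a) | [K+].[O-]C2=CCC[C@H]1[C@@H]2[C@@]23CCC=C[C@@]12C(=O)O/C3=C/CCC | intermediate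
20 | enol triflate (OTf on C7a, C7a=C3a) | O=S(=O)(OC2=CCC[C@H]1[C@@H]2[C@@]23CCC=C[C@@]12C(=O)O/C3=C/CCC)C(F)(F)F | intermediate
21 | ring-A enoic acid (CO2H on C7a, H on C3a) | OC(=O)C2=CCC[C@H]1[C@@H]2[C@@]23CCC=C[C@@]12C(=O)O/C3=C/CCC | intermediate
22 | pent-1-yne | CCCC#C | starting material
23 | 1-bromopent-1-yne | CCCC#CBr | intermediate
24 | enynoic acid (CO2H on C7a, pent-1-ynyl on C3a) | OC(=O)C2=C(C#CCCC)CC[C@H]1[C@@H]2[C@@]23CCC=C[C@@]12C(=O)O/C3=C/CCC | intermediate
25 | target: (Z)-butylidene butenolide on ring A, (E)-butylidene enol lactone on ring B, rings A and B syn on the cyclobutane | CCC/C=C1\OC(=O)C2=C1CC[C@H]1[C@@H]2[C@@]23CCC=C[C@@]12C(=O)O/C3=C/CCC | target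

Total step count: 17. Longest linear sequence: 16 (steps 1–15 and 17; step 16 is a side branch).

Steps most likely to fail

Step 17 (Proposed new method). The vinylic C–H metalation may not turn over with an alkyl-substituted bromoalkyne, the closure may leak into the 6-endo mode, or the (E) enol lactone may isomerize or open on heating with carbonate. The fallback uses known reactions only and runs from ketone 18 back to enynoic acid 24. Dehydrogenation of 18 with 2-iodoxybenzoic acid in DMSO at 65 °C should give the ring-A enone F1 (C3a=C4). I2 and pyridine in CH2Cl2 should give the 2-iodoenone F2. Sonogashira coupling with pent-1-yne 22 (PdCl2(PPh3)2, CuI, i-Pr2NH, THF) should give the alkynyl enone F3. Conjugate reduction with LiBH(s-Bu)3 in THF at −78 °C should give the lithium enolate F4, which PhNTf2 should trap as the alkynyl enol triflate F5. Hydroxycarbonylation as in step 15 should then give 24, which AgNO3 in acetone should close to 25 by the established 5-exo-dig cycloisomerization.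

Step 5. Reaction may be inefficient from the minor s-cis ester conformer, the allyl-type 1,4-biradical may close at the vinyl terminus (formal [4+2]), the vinylfuranone may dimerize thermally before irradiation, or the alkene may be attacked on the face anti to the ester oxygen. The fallback takes the diene out of the chromophore and runs from bromide 4 back to cycloadduct 9. Stille coupling of 4 with allyltributylstannane should give the allyl furanone ester F6. TFA should give the allyl furanone acid F7, and EDC·HCl with DMAP and 6 should give the tethered allyl furanone ester F8. Irradiation at 300 nm in acetone (sensitized enone–alkene [2+2]) should give the allyl cycloadduct F9. RuHCl(CO)(PPh3)3 in toluene at 80 °C should move the double bond to give the (E)-prop-1-enyl cycloadduct F10. Ethenolysis (ethene, second-generation Grubbs catalyst, CH2Cl2) should trim this to the vinyl compound 9.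

Step 11. The iodonium source may attack the ring-B alkene instead of the alkyne, and the anti addition may erode. The fallback runs from alkynoic acid 15 back to alcohol 17. Palladium-catalysed cyclization–allylation (PdCl2(PhCN)2 5 mol %, allyl chloride, K2CO3, THF, rt; anti oxypalladation, then allylation of the alkenylpalladium with retention) should give the (E)-but-3-enylidene lactone F11. Hydrogenation with RhCl(PPh3)3 under H2 (1 atm) in benzene, which saturates only the monosubstituted alkene, should give 17.

Further compounds
F1 | step 17 | ring-A enone (C7a=O, C3a=C4) | O=C2C=CC[C@H]1[C@@H]2[C@@]23CCC=C[C@@]12C(=O)O/C3=C/CCC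
F2 | step 17 | 2-iodoenone (iodine on C3a) | O=C2C(I)=CC[C@H]1[C@@H]2[C@@]23CCC=C[C@@]12C(=O)O/C3=C/CCC
F3 | step 17 | alkynyl enone (pent-1-ynyl on C3a) | O=C2C(C#CCCC)=CC[C@H]1[C@@H]2[C@@]23CCC=C[C@@]12C(=O)O/C3=C/CCC
F4 | step 17 | lithium enolate (C7a=C3a, pent-1-ynyl on C3a) | [Li+].[O-]C2=C(C#CCCC)CC[C@H]1[C@@H]2[C@@]23CCC=C[C@@]12C(=O)O/C3=C/CCC
F5 | step 17 | alkynyl enol triflate (OTf on C7a, pent-1-ynyl on C3a) | O=S(=O)(OC2=C(C#CCCC)CC[C@H]1[C@@H]2[C@@]23CCC=C[C@@]12C(=O)O/C3=C/CCC)C(F)(F)F
F6 | step 5 | tert-butyl 2-(4-allyl-2-methoxy-5-oxo-2,5-dihydrofuran-3-yl)acetate | COC1OC(=O)C(CC=C)=C1CC(=O)OC(C)(C)C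
F7 | step 5 | 2-(4-allyl-2-methoxy-5-oxo-2,5-dihydrofuran-3-yl)acetic acid | COC1OC(=O)C(CC=C)=C1CC(=O)O
F8 | step 5 | (R)-cyclohex-2-en-1-yl 2-(4-allyl-2-methoxy-5-oxo-2,5-dihydrofuran-3-yl)acetate | COC1OC(=O)C(CC=C)=C1CC(=O)O[C@H]1C=CCCC1
F9 | step 5 | allyl cycloadduct (as 9 with allyl on C7a') | COC1OC(=O)[C@]2(CC=C)[C@H]3CCC[C@H]4OC(=O)C[C@@]12[C@@H]34
F10 | step 5 | (E)-prop-1-enyl cycloadduct (as 9 with prop-1-enyl on C7a') | COC1OC(=O)[C@]2(/C=C/C)[C@H]3CCC[C@H]4OC(=O)C[C@@]12[C@@H]34
F11 | step 11 | (E)-but-3-enylidene enol lactone B, 7a-hydroxyl | O[C@@H]2CCC[C@H]1[C@@H]2[C@@]23CCC=C[C@@]12C(=O)O/C3=C/CC=C
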